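**Strategy.** The aromatic ring of the tetralin (C4a, C5, C6, C7, C8, C8a) is annulated onto the intact carvone-derived cyclohexane by disconnecting C8–C8a and C4a–C5. This exploits the fact that C5–C6–C7–C8, with the C5 and C6 oxygens and the C7 formyl carbon, are a 4-methoxyacetoacetyl unit whose alkylidene carbon (C8) already bears the pyranone through C3'. In one pot the kinetic silyl enol ether of trans-carvomenthone adds to this alkylidene β-keto thioester, the methoxy-bearing methylene condenses on the ring ketone and DDQ aromatises. Placing the C5 oxygen on the acceptor as a methoxy group removes any later oxidation of a deactivated phenol.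

Key step: step 9

Numbering: tetralin C1 (isopropyl), C4 (methyl), C4a, C5 to C8, C8a; pyranone atoms primed.
Remark on the precursor design: the acceptor carries one extra methoxy group on the carbon that becomes C5; the bonds formed and the ring closed are unchanged, and C7 stays an S-ethyl thioester.
Structure check: (S)-carvone supplies C1 as R and trans-carvomenthone supplies C4 as S (trans-1,4), which matches the target as given.
Assumption: the target leaves the hindered C8–C3' axis unassigned, so it is not controlled here; atropisomers, if they are configurationally stable, would be equilibrated thermally or separated at the end.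

Step 1
Reactants: 1 (S)-(+)-carvone
Product: 3 (2S,5S)-trans-carvomenthone [(2S,5S)-2-methyl-5-(propan-2-yl)cyclohexan-1-one], via carvomenthone C2-epimer mixture 2 (not isolated)
Conditions: H2 (1 atm), PtO2 (cat.), MeOH, rt, stopped after 2 equiv H2; N2 purge; then NaOMe (0.2 equiv), rt
Reagents that add atoms: none
Why: Heterogeneous hydrogenation over platinum saturates both C=C bonds without moving the isopropenyl double bond into the ring, so C5 stays S, and methoxide equilibration through the enolate should favour the diequatorial trans isomer (C2 = S); residual cis epimer is tolerable because this centre is again α to a ketone in 16.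

Step 2
Reactants: 3 (2S,5S)-trans-carvomenthone
Product: 4 trimethyl{[(3R,6S)-6-methyl-3-(propan-2-yl)cyclohex-1-en-1-yl]oxy}silane (kinetic enol ether)
Conditions: LiN(iPr)2 (1.1 equiv), THF, −78 °C, slow addition of ketone; TMSCl, −78 °C → rt; distillation
Reagents that add atoms: chlorotrimethylsilane, C[Si](C)(C)Cl
Why: Kinetic deprotonation of a 2-methylcyclohexanone by the hindered amide takes the unsubstituted α-methylene and O-silylation freezes that regiochemistry, while excess base at low temperature prevents enolate equilibration, so the methyl-bearing centre is untouched.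

Step 3
Reactants: 5 methoxyacetyl chloride; 6 Meldrum's acid (2,2-dimethyl-1,3-dioxane-4,6-dione)
Product: 7 5-(1-hydroxy-2-methoxyethylidene)-2,2-dimethyl-1,3-dioxane-4,6-dione
Conditions: pyridine (2 equiv), CH2Cl2, 0 °C → rt
Reagents that add atoms: none
Why: C-acylation of the highly acidic Meldrum's acid by an acid chloride is a standard entry to acyl Meldrum's acids, which rest as the hydrogen-bonded enol.

Step 4
Reactants: 7 5-(1-hydroxy-2-methoxyethylidene)-2,2-dimethyl-1,3-dioxane-4,6-dione
Product: 8 S-ethyl 4-methoxy-3-oxobutanethioate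
Conditions: EtSH (3 equiv), PhMe, 80 °C, sealed tube
Reagents that add atoms: ethanethiol, CCS
Why: Thermolysis of the acyl Meldrum's acid releases acetone and CO2 to give an acylketene that the thiol traps, the usual preparation of β-keto thioesters.

Step 5
Reactants: 9 4-methoxy-6-methyl-2H-pyran-2-one
Product: 10 4-methoxy-6-methyl-2-oxo-2H-pyran-3-carbaldehyde
Conditions: Cl2CHOMe (1.5 equiv), TiCl4 (2.2 equiv), CH2Cl2, 0 °C → rt; H2O
Reagents that add atoms: dichloromethyl methyl ether, COC(Cl)Cl; water, O
Why: Rieche formylation attacks C3, the carbon activated by both the 4-methoxy group and, vinylogously, the ring oxygen; formylating before the styryl arm exists leaves no electron-rich arene to compete.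

Step 6
Reactants: 10 4-methoxy-6-methyl-2-oxo-2H-pyran-3-carbaldehyde
Product: 11 3-(dimethoxymethyl)-4-methoxy-6-methyl-2H-pyran-2-one
Conditions: HC(OMe)3 (3 equiv), TsOH·H2O (cat.), MeOH, rt
Reagents that add atoms: trimethyl orthoformate, COC(OC)OC
Why: Acid-catalysed acetalisation with orthoformate as water scavenger masks the aldehyde for the basic condensation, and any exchange of the 4-methoxy group with methanol is degenerate.

Step 7
Reactants: 11 3-(dimethoxymethyl)-4-methoxy-6-methyl-2H-pyran-2-one; 12 3,4-dimethoxybenzaldehyde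
Product: 14 6-[(E)-2-(3,4-dimethoxyphenyl)ethenyl]-4-methoxy-2-oxo-2H-pyran-3-carbaldehyde, via styryl dimethyl acetal 13 (not isolated)
Conditions: Mg(OMe)2 (2.5 equiv), MeOH, reflux; then 1 M aq. HCl, THF, rt
Reagents that add atoms: water, O
Why: Vinylogous aldol condensation of the 6-methyl group (magnesium dienolate) with the aryl aldehyde, the established route to styrylpyranones, gives the thermodynamically favoured E alkene, and the base-stable acetal is hydrolysed in the acidic work-up.

Step 8
Reactants: 14 6-[(E)-2-(3,4-dimethoxyphenyl)ethenyl]-4-methoxy-2-oxo-2H-pyran-3-carbaldehyde; 8 S-ethyl 4-methoxy-3-oxobutanethioate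
Product: 15 S-ethyl 2-(methoxyacetyl)-3-{6-[(E)-2-(3,4-dimethoxyphenyl)ethenyl]-4-methoxy-2-oxo-2H-pyran-3-yl}prop-2-enethioate (mixture of isomers at the new alkene)
Conditions: TiCl4 (2 equiv), pyridine (4 equiv), THF, 0 °C → rt
Reagents that add atoms: none
Why: Knoevenagel condensation in its TiCl4/pyridine variant activates the hindered push–pull aldehyde without a nucleophilic amine that could displace the 4'-methoxy group; the geometry of the new alkene is irrelevant because C8 becomes sp3 and then aromatic.

Step 9
Reactants: 4 trimethyl{[(3R,6S)-6-methyl-3-(propan-2-yl)cyclohex-1-en-1-yl]oxy}silane (1.5 equiv); 15 S-ethyl 2-(methoxyacetyl)-3-{6-[(E)-2-(3,4-dimethoxyphenyl)ethenyl]-4-methoxy-2-oxo-2H-pyran-3-yl}prop-2-enethioate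
Product: 18 S-ethyl (1R,4S)-6-hydroxy-5-methoxy-4-methyl-1-(propan-2-yl)-8-{6-[(E)-2-(3,4-dimethoxyphenyl)ethenyl]-4-methoxy-2-oxo-2H-pyran-3-yl}tetralin-7-carbothioate, via Michael adduct 16 (not isolated), via hexahydronaphthalenone 17 (not isolated)
Conditions: TiCl4 (2.2 equiv), CH2Cl2, −78 °C; then TsOH·H2O (3 equiv), ClCH2CH2Cl, 60 °C; then DDQ (1.1 equiv), rt
Reagents that add atoms: none
Why: TiCl4 chelates the β-keto thioester of 15 and the unsubstituted enol ether carbon of 4 adds to the alkylidene carbon (Mukaiyama–Michael addition, bond C8–C8a) to give diketone 16; TsOH then enolises the methoxyacetyl group toward its methoxy-bearing methylene, which adds to the ring carbonyl and dehydrates (bond C4a–C5), and DDQ removes the C8 and C8a hydrogens from the enolised β-keto thioester 17. The closest known reactions are the Robinson-type annulation of ketones with alkylidene acetoacetates, the annulation with methoxymethyl vinyl ketone that gives 2-methoxy enones, and quinone dehydrogenation of cyclohexenone carboxylates to salicylates. The single new ring closes by intramolecular aldol condensation in the 6-(enolendo)-exo-trig mode. No new stereocentre survives, since the sp3 centres formed at C7, C8 and C8a are erased on aromatisation; C1 is inherited from carvone, and C4 is α to a ketone in 16, where the all-equatorial trans arrangement is the thermodynamic one. The step needs chemoselectivity for the chelated, doubly activated alkene over the styrylpyranone diene, regioselectivity from the kinetic enol ether, and retention at C4 once the enone exists, which the hydrogen-bonded enol form of 17 and prompt addition of about one equivalent of DDQ should secure. Because the pyranone is attached while C8 is still sp3, the peri-crowded C8–C3' bond never has to be formed on an arene.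

Step 10
Reactants: 18 S-ethyl (1R,4S)-6-hydroxy-5-methoxy-4-methyl-1-(propan-2-yl)-8-{6-[(E)-2-(3,4-dimethoxyphenyl)ethenyl]-4-methoxy-2-oxo-2H-pyran-3-yl}tetralin-7-carbothioate
Product: 19 (1R,4S)-6-hydroxy-5-methoxy-4-methyl-1-(propan-2-yl)-8-{6-[(E)-2-(3,4-dimethoxyphenyl)ethenyl]-4-methoxy-2-oxo-2H-pyran-3-yl}tetralin-7-carbaldehyde
Conditions: Et3SiH (4 equiv), 10% Pd/C (10 mol% Pd), acetone, rt; dilute aq. HCl work-up
Reagents that add atoms: none
Why: Fukuyama reduction (oxidative addition of zerovalent palladium into the acyl–sulfur bond, hydride transfer from the silane, reductive elimination) stops at the aldehyde and leaves the pyranone lactone and the methyl ethers alone; the acidic work-up cleaves any silyl ether formed at O6.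

Step 11
Reactants: 19 (1R,4S)-6-hydroxy-5-methoxy-4-methyl-1-(propan-2-yl)-8-{6-[(E)-2-(3,4-dimethoxyphenyl)ethenyl]-4-methoxy-2-oxo-2H-pyran-3-yl}tetralin-7-carbaldehyde
Product: 20 heimiomycin B
Conditions: BBr3 (10 equiv), CH2Cl2, −78 °C → rt; MeOH then H2O, under Ar
Reagents that add atoms: none
Why: Global O-demethylation by boron complexation and bromide attack on methyl cleaves the three aryl methyl ethers and the pyranone methyl ether (a vinylogous methyl ester), while the remote benzylic stereocentres C1 and C4 are not involved.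

**Compound list**

1 | (S)-(+)-carvone | CC(=C)[C@H]1CC=C(C)C(=O)C1 | starting material
2 | (5S)-carvomenthone, mixture of C2 epimers | CC(C)[C@H]1CCC(C)C(=O)C1 | intermediate (not isolated)
3 | (2S,5S)-trans-carvomenthone | CC(C)[C@H]1CC[C@H](C)C(=O)C1 | intermediate
4 | trimethyl{[(3R,6S)-6-methyl-3-(propan-2-yl)cyclohex-1-en-1-yl]oxy}silane | CC(C)[C@H]1CC[C@H](C)C(O[Si](C)(C)C)=C1 | intermediate
5 | methoxyacetyl chloride | COCC(Cl)=O | starting material
6 | Meldrum's acid | CC1(C)OC(=O)CC(=O)O1 | starting material
7 | 5-(1-hydroxy-2-methoxyethylidene)-2,2-dimethyl-1,3-dioxane-4,6-dione | COCC(O)=C1C(=O)OC(C)(C)OC1=O | intermediate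
8 | S-ethyl 4-methoxy-3-oxobutanethioate | CCSC(=O)CC(=O)COC | intermediate
9 | 4-methoxy-6-methyl-2H-pyran-2-one | COc1cc(C)oc(=O)c1 | starting material
10 | 4-methoxy-6-methyl-2-oxo-2H-pyran-3-carbaldehyde | COc1cc(C)oc(=O)c1C=O | intermediate
11 | 3-(dimethoxymethyl)-4-methoxy-6-methyl-2H-pyran-2-one | COc1cc(C)oc(=O)c1C(OC)OC | intermediate
12 | 3,4-dimethoxybenzaldehyde | COc1ccc(C=O)cc1OC | starting material
13 | 3-(dimethoxymethyl)-6-[(E)-2-(3,4-dimethoxyphenyl)ethenyl]-4-methoxy-2H-pyran-2-one | COC(OC)c1c(OC)cc(/C=C/c2ccc(OC)c(OC)c2)oc1=O | intermediate (not isolated)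
14 | 6-[(E)-2-(3,4-dimethoxyphenyl)ethenyl]-4-methoxy-2-oxo-2H-pyran-3-carbaldehyde | O=Cc1c(OC)cc(/C=C/c2ccc(OC)c(OC)c2)oc1=O | intermediate
15 | S-ethyl 2-(methoxyacetyl)-3-{6-[(E)-2-(3,4-dimethoxyphenyl)ethenyl]-4-methoxy-2-oxo-2H-pyran-3-yl}prop-2-enethioate (isomer mixture at the alkylidene bond) | CCSC(=O)C(C(=O)COC)=Cc1c(OC)cc(/C=C/c2ccc(OC)c(OC)c2)oc1=O | intermediate
16 | Michael adduct: S-ethyl 2-(methoxyacetyl)-3-(pyranonyl)-3-[3-methyl-2-oxo-6-(propan-2-yl)cyclohexyl]propanethioate, C1 and C4 centres as in 18, new centres unassigned | CC(C)[C@H]1CC[C@H](C)C(=O)C1C(C(C(=O)COC)C(=O)SCC)c1c(OC)cc(/C=C/c2ccc(OC)c(OC)c2)oc1=O | intermediate (not isolated)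
17 | hexahydronaphthalenone (keto form of the dienol): 5-methoxy-6-oxo-4a(5)-ene with C7 thioester and C8 pyranone, C1 and C4 centres as in 18 | CC(C)[C@H]1CC[C@H](C)C2=C(OC)C(=O)C(C(=O)SCC)C(c3c(OC)cc(/C=C/c4ccc(OC)c(OC)c4)oc3=O)C21 | intermediate (not isolated)
18 | S-ethyl (1R,4S)-6-hydroxy-5-methoxy-4-methyl-1-(propan-2-yl)-8-{6-[(E)-2-(3,4-dimethoxyphenyl)ethenyl]-4-methoxy-2-oxo-2H-pyran-3-yl}tetralin-7-carbothioate | CC(C)[C@H]1CC[C@H](C)c2c(OC)c(O)c(C(=O)SCC)c(-c3c(OC)cc(/C=C/c4ccc(OC)c(OC)c4)oc3=O)c21 | intermediate
19 | (1R,4S)-6-hydroxy-5-methoxy-4-methyl-1-(propan-2-yl)-8-{6-[(E)-2-(3,4-dimethoxyphenyl)ethenyl]-4-methoxy-2-oxo-2H-pyran-3-yl}tetralin-7-carbaldehyde | CC(C)[C@H]1CC[C@H](C)c2c(OC)c(O)c(C=O)c(-c3c(OC)cc(/C=C/c4ccc(OC)c(OC)c4)oc3=O)c21 | intermediate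
20 | heimiomycin B | CC(C)[C@H]1CC[C@H](C)c2c(O)c(O)c(C=O)c(-c3c(O)cc(/C=C/c4ccc(O)c(O)c4)oc3=O)c21 | target

**Totals**

Total step count: 11. Longest linear sequence: 7 steps (9 to 20, steps 5 to 11).

**Steps most likely to fail**

Step 9. The conjugate addition may stall at the alkylidene carbon, which is shielded by the C2' carbonyl and the C4' methoxy group and deactivated by push–pull conjugation. The diketone may also close through oxygen to a 4H-pyran or revert by retro-Michael cleavage, and C4 may epimerise by γ-deprotonation before aromatisation. The fallback reverses the roles of the partners and sets out from 4 and 14. A TiCl4-mediated Mukaiyama aldol addition (CH2Cl2, −78 °C) should give the β-hydroxy ketone F1, and TsOH-catalysed dehydration the (E)-arylidene ketone F2. DBU-catalysed Michael addition of the β-keto thioester 8 to F2 (THF, rt) should then give diketone 16. This is cyclised and aromatised with TsOH·H2O and DDQ as in the second half of step 9, and the fallback comes back to the route at 18. This is the classical arylidene ketone plus acetoacetate annulation, in which the first bond to C8 is made by addition to an aldehyde and the second by a small stabilised carbanion.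

Step 10. Oxidative addition into the acyl–sulfur bond, flanked by the C6 hydroxyl and the C8 pyranone, may be slow, while silane-derived hydrogen on palladium saturates the styryl double bond. The fallback sets out from 18 and replaces the catalytic reduction by two chemoselective steps. NaBH4 (THF/EtOH, 0 °C → rt) should reduce the thioester to the salicyl alcohol F3, the pyranone being a vinylogous carbonate that resists borohydride. MnO2 (CH2Cl2, rt) should then oxidise the benzylic alcohol, and the fallback comes back to the route at 19.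

Step 11. Cleavage of the pyranone methyl ether may lag behind the aryl ethers, while excess BBr3 and HBr degrade the aldehyde-bearing polyphenol. The fallback sets out from 19 and stages the unmasking by two different mechanisms. LiI (EtOAc, reflux) should remove only the vinylogous ester methyl group by SN2 attack, giving the 4'-hydroxy compound F4. BCl3/n-Bu4NI (CH2Cl2, −78 → 0 °C) should then cleave the three aryl methyl ethers under milder Lewis acidity, and the fallback comes back to the route at 20.

**Further compounds**

F1 | step 9 | 6-{hydroxy[6-((E)-3,4-dimethoxystyryl)-4-methoxy-2-oxo-2H-pyran-3-yl]methyl} derivative of (2S,5S)-carvomenthone (ring centres unchanged, new centres unassigned) | CC(C)[C@H]1CC[C@H](C)C(=O)C1C(O)c1c(OC)cc(/C=C/c2ccc(OC)c(OC)c2)oc1=O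
F2 | step 9 | (E)-6-{[6-((E)-3,4-dimethoxystyryl)-4-methoxy-2-oxo-2H-pyran-3-yl]methylidene} derivative of (2S,5S)-carvomenthone (ring centres unchanged) | CC(C)[C@H]1CC[C@H](C)C(=O)/C1=C/c1c(OC)cc(/C=C/c2ccc(OC)c(OC)c2)oc1=O
F3 | step 10 | (1R,4S)-7-(hydroxymethyl)-5-methoxy-4-methyl-1-(propan-2-yl)-8-{6-[(E)-2-(3,4-dimethoxyphenyl)ethenyl]-4-methoxy-2-oxo-2H-pyran-3-yl}tetralin-6-ol | CC(C)[C@H]1CC[C@H](C)c2c(OC)c(O)c(CO)c(-c3c(OC)cc(/C=C/c4ccc(OC)c(OC)c4)oc3=O)c21
F4 | step 11 | (1R,4S)-6-hydroxy-5-methoxy-4-methyl-1-(propan-2-yl)-8-{6-[(E)-2-(3,4-dimethoxyphenyl)ethenyl]-4-hydroxy-2-oxo-2H-pyran-3-yl}tetralin-7-carbaldehyde | CC(C)[C@H]1CC[C@H](C)c2c(OC)c(O)c(C=O)c(-c3c(O)cc(/C=C/c4ccc(OC)c(OC)c4)oc3=O)c21
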